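The teal run and the amber run differ in their acid charge, so together they show what acid does to the substrate, and the flask's acid lies between theirs.

in all of them: substrate 13 mM
- teal: acid 0.26 mM; scavenger 19.5 mM; run made earlier
- amber: acid 0.58 mM; scavenger 19.5 mM; run made earlier
- green: acid 0.39 mM; scavenger 39 mM; run made earlier
- flask: acid 0.390 mM; scavenger 19.5 mM; time 12 min

- teal (time / min: substrate / %, product / %): 1.50: 79.4, 20.0; 3.00: 64.0, 35.4; 5.00: 47.7, 52.5; 6.00: 40.3, 59.0; 8.00: 31.1, 68.0; 10.0: 23.7, 76.5
- amber (time / min: substrate / %, product / %): 0.833: 78.8, 19.7; 1.33: 68.7, 30.1; 2.00: 57.0, 41.1; 4.00: 33.3, 66.6; 6.00: 18.8, 80.5; 10.0: 6.5, 94.0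
- green (time / min: substrate / %, product / %): 0.833: 84.3, 14.9; 1.33: 76.7, 23.6; 2.50: 61.8, 38.5; 5.00: 36.4, 63.1; 10.0: 14.7, 86.3

(standard deviation of a reading: 0.5 percentage points)

- acid is the free proton; pH is minus the decimal logarithm of its molar concentration

- part of the substrate that has reacted at 12 min
- pH of the solution at 12 min

I treat the acid as staying at its charge, so substrate decays with a pseudo-first-order constant k: the logarithm of charged over left, divided by time. The last readings give 0.144 min⁻¹ in the teal run and 0.273 min⁻¹ in the amber run. The first teal reading gives 0.154 min⁻¹, more than the last, so k sags within a run, and I keep the last readings, which lie nearest 12 min. Acid rises 2.23-fold but k 1.90-fold, so I draw a line in acid with an acid-free correction of 0.0389 min⁻¹. At the flask's 0.390 mM the line gives 0.197 min⁻¹, the apparent constant at this acid, k_f, and the correction is less than k_f.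

The green run holds this acid with twice the scavenger. k_f puts its substrate at 13.9% after 10.0 min, against a reading of 14.7%, with a scatter of 0.5 percentage points. For the flask at 12 min, k_f leaves 9.46%, so I commit to 90.5% reacted.

The forecast says 90% and pH 3.42, noting: “Green matches this, so scavenger has little or no effect.” For the pH I keep its nominal 3.41, that of the charged acid.

The flask gives 90.6% and pH 3.40.

    substrate → weak acid + product (k = 0.0330 min⁻¹)
    weak acid → by-product carried off (k = 0.0560 min⁻¹)
    substrate + acid → weak acid + acid + product (k = 410 M⁻¹ min⁻¹)
    substrate + weak acid ⇌ idle adduct, settled at all times (K = 72.0 M⁻¹)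
    weak acid ⇌ conjugate base + acid, settled at all times (K = 5.00 × 10⁻⁵ M)
    weak acid + scavenger → scavenged by-product (k = 670 M⁻¹ min⁻¹)

The flask holds 9.4% of its substrate at 12.0 min, where k_f left 9.46%, and its acid stands at 102% of charge. Reading at 9.80 min or 15.9 min moves c by 5 points, and so does an acid charge of 0.300 mM or 0.550 mM. Read at 3.0 min instead, k_f leaves 55.4%, which means 44.6% reacted, and that neighbouring flask gives 45.5%.

The runs are simulated for substances that don't exist; noise was put on by code.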